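**Plan**
Ring numbering: C1 ketone, C2 (bearing C7H2OH)=C3, C4 (O-propanoyl), C5 (isopropyl), C6 (O-acyl). The retrosynthesis cuts the C6–O acyl bond first. It then cuts the C4–O bond, going back with inversion to the epimeric alcohol and, by Baeyer–Villiger logic, to a C4 acetyl group. Last it cuts C3–C4 and C5–C6 of the carbocycle.
Enabling feature: the C1 ketone is conjugated to C2=C3, C6 bears oxygen, and the C4/C5 pair can carry acetyl and isopropyl. This pattern is what a 1-methoxy-3-silyloxy diene (C3=C2–C1=C6) leaves after adding to a C4=C5 enone and losing methanol from C3.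
Forward: C3–C2–C7 comes from methyl 3-methoxyacrylate and C1–C6 from a glycolic N-methoxy-N-methylamide. They are joined at sp2 carbon, so C2 never bears hydrogen; this removes any regiochemical choice on enolisation and any β-elimination of the C7 oxygen. The only ring closes in step 7, followed by enone unveiling, C4 oxidation and inversion, C6 acylation and desilylation.
Stereochemistry: the chiral boron cation sets the absolute sense, and the E-enone makes C4/C5 trans. The (1E,3Z)-diene and endo addition put C6–O trans to isopropyl. The Baeyer–Villiger migration retains C4 and the Mitsunobu step inverts it. The side-chain E-alkene comes from a stabilised ylide.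

Key step: step 7

Assumption: the catalyst enantiomer is assigned from the usual binding picture of this cation with enones. In that picture boron sits on the convex face at the carbonyl lone pair syn to the vinyl group, the enone is s-trans with an α-C–H···O contact to the ring oxygen, and the diene adds on the face turned away from the diphenyl-bearing carbon. This calls for the (R)-diphenylprolinol-derived catalyst. Both antipodes are commercial, so the other is taken, with nothing else changed, if the sense proves reversed.

Step 1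
Reactants: 1 methyl (E)-3-methoxyacrylate
Product: 3 methyl (Z)-2-iodo-3-methoxyacrylate, via iodoacetate adduct 2 (not isolated)
Conditions: NIS, AcOH, CH2Cl2, rt; then Et3N, rt
Reagents that add atoms: N-iodosuccinimide, O=C1CCC(=O)N1I; acetic acid, CC(=O)O (held in 2 only)
Why: Electrophilic iodine adds to the nucleophilic α-carbon of the push–pull alkene, acetate caps the oxocarbenium ion, and Et3N removes the acidic C2–H with loss of acetate (halogenation by addition–elimination), giving the more stable isomer with OMe anti to the ester.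

Step 2
Reactants: 3 methyl (Z)-2-iodo-3-methoxyacrylate
Product: 4 (Z)-2-iodo-3-methoxyprop-2-en-1-ol
Conditions: i-Bu2AlH (2.3 equiv), CH2Cl2, −78 °C; aq. potassium sodium tartrate
Reagents that add atoms: none
Why: Ester-to-allylic-alcohol reduction with i-Bu2AlH is a 1,2-process at −78 °C that leaves the vinyl iodide and the enol ether alone, and the non-acidic tartrate work-up protects the acid-labile product.

Step 3
Reactants: 4 (Z)-2-iodo-3-methoxyprop-2-en-1-ol
Product: 5 (Z)-tert-butyl[(2-iodo-3-methoxyprop-2-en-1-yl)oxy]diphenylsilane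
Conditions: TBDPSCl, imidazole, CH2Cl2, 0 °C → rt
Reagents that add atoms: tert-butyldiphenylsilyl chloride, CC(C)(C)[Si](Cl)(c1ccccc1)c1ccccc1
Why: Imidazole-promoted silylation of a primary alcohol is routine, and the bulky, weakly basic TBDPS ether is chosen to resist O→C silyl shift in step 5 and acid in steps 7 and 8.

Step 4
Reactants: 6 2-chloro-N-methoxy-N-methylacetamide; 7 4-methoxybenzyl alcohol
Product: 8 N-methoxy-2-(4-methoxybenzyloxy)-N-methylacetamide
Conditions: NaH, n-Bu4NI (cat.), THF, 0 °C → rt
Reagents that add atoms: none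
Why: In this Williamson ether synthesis the alkoxide of 7 displaces the activated primary chloride of 6 faster than it attacks the deactivated amide carbonyl.

Step 5
Reactants: 5 (Z)-tert-butyl[(2-iodo-3-methoxyprop-2-en-1-yl)oxy]diphenylsilane; 8 N-methoxy-2-(4-methoxybenzyloxy)-N-methylacetamide
Product: 11 (E)-4-methoxy-1-(4-methoxybenzyloxy)-3-(tert-butyldiphenylsilyloxymethyl)but-3-en-2-one, via alkenylmagnesium chloride 9 (not isolated), via (Z)-enone 10 (not isolated)
Conditions: i-PrMgCl·LiCl, THF, −40 → −20 °C; 8, −20 → 0 °C; aq. NH4Cl; then camphor-10-sulfonic acid (5 mol %), CH2Cl2, rt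
Reagents that add atoms: isopropylmagnesium chloride–lithium chloride, CC(C)[Mg]Cl.[Li+].[Cl-] (held in 9 only)
Why: Iodine–magnesium exchange on an alkenyl iodide goes with retention and gives a reagent stabilised by the cis methoxy group, its addition to 8 stops at the chelated tetrahedral adduct (Weinreb ketone synthesis), and catalytic acid then equilibrates the push–pull alkene through its O-protonated form to the more stable isomer with OMe anti to the acyl group.

Step 6
Reactants: 11 (E)-4-methoxy-1-(4-methoxybenzyloxy)-3-(tert-butyldiphenylsilyloxymethyl)but-3-en-2-one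
Product: 12 (1E,3Z)-3-(tert-butyldimethylsilyloxy)-2-(tert-butyldiphenylsilyloxymethyl)-1-methoxy-4-(4-methoxybenzyloxy)buta-1,3-diene
Conditions: TBSOTf, Et3N, Et2O, −78 → 0 °C
Reagents that add atoms: tert-butyldimethylsilyl trifluoromethanesulfonate, CC(C)(C)[Si](C)(C)OS(=O)(=O)C(F)(F)F
Why: Soft enolisation with a silyl triflate and Et3N can only remove a C6 proton, and deprotonation of the O-silylated ketone in the conformer that keeps OPMB away from the C2 branch gives the Z silyl enol ether, as is usual for α-alkoxy ketones.

Step 7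
Reactants: 12 (1E,3Z)-3-(tert-butyldimethylsilyloxy)-2-(tert-butyldiphenylsilyloxymethyl)-1-methoxy-4-(4-methoxybenzyloxy)buta-1,3-diene; 13 (E)-5-methylhex-3-en-2-one
Product: 14 (3S,4S,5S,6R)-4-acetyl-1-(tert-butyldimethylsilyloxy)-2-(tert-butyldiphenylsilyloxymethyl)-5-isopropyl-3-methoxy-6-(4-methoxybenzyloxy)cyclohex-1-ene (ring numbering of the plan; OMe, acetyl and OPMB on one face, isopropyl on the other)
Conditions: (R)-3,3-diphenyl-1-(2-methylphenyl)tetrahydro-1H,3H-pyrrolo[1,2-c][1,3,2]oxazaborole (20 mol %), (CF3SO2)2NH (18 mol %), CH2Cl2, −78 → −40 °C; Et3N quench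
Reagents that add atoms: none
Why: The N-protonated oxazaborolidine binds the carbonyl oxygen of s-trans 13 at boron and lowers its LUMO, so that the most nucleophilic diene terminus C6 (pushed by the C3 methoxy and C1 silyloxy groups) attacks the β-carbon C5 while C3 closes onto C4 in a concerted but asynchronous normal-demand [4+2] cycloaddition. The closest known reaction type is the oxazaborolidinium-catalysed enantioselective Diels–Alder addition of silyloxy dienes to acyclic enones. The one new ring, the six-membered carbocycle C1–C6, closes by intermolecular suprafacial union of the four diene carbons with the two alkene carbons, forming C3–C4 and C5–C6 in one event and leaving C1=C2 as a silyl enol ether. C4 and C5 come out trans because the E geometry of 13 is conserved, C3 and C6 come out cis because both oxygen substituents sit outside on the (1E,3Z)-diene, the endo acetyl group ends cis to C3–OMe and C6–OPMB so that C6–O is trans to isopropyl, and the absolute sense at all four centres follows from the enone face left open by the diphenyl-bearing carbon of the catalyst. The step needs regioselectivity, which two matched donors (C3–OMe, C1–OSi) outweighing the single donor on C6 secure, and it needs endo selectivity, which secondary overlap with the boron-bound acetyl group favours (an exo adduct differs only at C3, which is lost, and at C6, which can be equilibrated next to the later C1 ketone). It also needs survival of the diene, which the bulky TBS enol ether and the poorly basic TBDPS ether are chosen to help.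

Step 8
Reactants: 14 the cycloadduct
Product: 15 (4R,5S,6R)-4-acetyl-2-(tert-butyldiphenylsilyloxymethyl)-5-isopropyl-6-(4-methoxybenzyloxy)cyclohex-2-en-1-one
Conditions: 1 M aq. HCl, THF, 0 °C
Reagents that add atoms: none
Why: Acid ionises the allylic C3–OMe bond with the push of the silyl enol ether and water takes the silyl group (β-alkoxy elimination typical of such cycloadducts), the more basic, unhindered OMe leaving in preference to the C7 silyloxy group, while C4, C5 and C6 keep the all-equatorial arrangement that is also the thermodynamic one.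

Step 9
Reactants: 15 the 4-acetyl enone
Product: 16 (4R,5S,6R)-4-acetoxy-2-(tert-butyldiphenylsilyloxymethyl)-5-isopropyl-6-(4-methoxybenzyloxy)cyclohex-2-en-1-one
Conditions: mCPBA, CH2Cl2, rt
Reagents that add atoms: 3-chloroperoxybenzoic acid, OOC(=O)c1cccc(Cl)c1
Why: In this Baeyer–Villiger oxidation the peracid adds to the unconjugated acetyl carbonyl and the secondary C4 migrates in preference to methyl with retention of configuration, while the enone carbonyl and its electron-poor alkene do not compete.

Step 10
Reactants: 16 the C4 acetate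
Product: 17 (4R,5S,6R)-4-hydroxy-2-(tert-butyldiphenylsilyloxymethyl)-5-isopropyl-6-(4-methoxybenzyloxy)cyclohex-2-en-1-one
Conditions: K2CO3 (0.2 equiv), MeOH, 0 °C
Reagents that add atoms: none
Why: Carbonate-catalysed transesterification removes the only ester, low temperature and short contact limit conjugate addition of methoxide, and C6 already has its more stable configuration.

Step 11
Reactants: 17 the C4 alcohol; 18 propanoic acid
Product: 19 (4S,5S,6R)-2-(tert-butyldiphenylsilyloxymethyl)-5-isopropyl-6-(4-methoxybenzyloxy)-4-(propanoyloxy)cyclohex-2-en-1-one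
Conditions: PPh3, DIAD, toluene, 0 °C → rt
Reagents that add atoms: none
Why: In this Mitsunobu esterification propanoate displaces the activated allylic C4–O bond in an SN2 process with inversion, which puts the C4 oxygen cis to isopropyl, and SN2′ attack is blocked because it would have to occur at the fully substituted α-carbon C2.

Step 12
Reactants: 19 the C4 propanoate
Product: 20 (4S,5R,6R)-6-hydroxy-2-(tert-butyldiphenylsilyloxymethyl)-5-isopropyl-4-(propanoyloxy)cyclohex-2-en-1-one (same spatial arrangement; the C5 descriptor changes by priority only)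
Conditions: DDQ, CH2Cl2/pH 7 phosphate buffer, 0 °C → rt
Reagents that add atoms: none
Why: Oxidative PMB cleavage (hydride abstraction from the electron-rich benzylic position, then hydrolysis of the oxocarbenium ion) leaves silyl ether, ester and enone untouched.

Step 13
Reactants: 21 (tert-butyldimethylsilyloxy)acetaldehyde; 22 ethyl 2-(triphenylphosphoranylidene)propanoate
Product: 23 ethyl (E)-4-(tert-butyldimethylsilyloxy)-2-methylbut-2-enoate
Conditions: CH2Cl2, rt
Reagents that add atoms: none
Why: Wittig olefination with a stabilised α-methyl ylide gives the trisubstituted enoate with the ester trans to the CH2O group (E).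

Step 14
Reactants: 23 ethyl (E)-4-(tert-butyldimethylsilyloxy)-2-methylbut-2-enoate
Product: 24 (E)-4-(tert-butyldimethylsilyloxy)-2-methylbut-2-enoic acid
Conditions: LiOH, THF/MeOH/H2O, 0 °C → rt; 1 M HCl to pH 4, 0 °C
Reagents that add atoms: lithium hydroxide, [Li+].[OH-]
Why: Saponification of the ethyl ester is routine, and the primary TBS ether tolerates LiOH and brief acidification to pH 4.

Step 15
Reactants: 20 the C6 alcohol; 24 (E)-4-(tert-butyldimethylsilyloxy)-2-methylbut-2-enoic acid
Product: 25 (4S,5S,6R)-6-[(E)-4-(tert-butyldimethylsilyloxy)-2-methylbut-2-enoyloxy]-2-(tert-butyldiphenylsilyloxymethyl)-5-isopropyl-4-(propanoyloxy)cyclohex-2-en-1-one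
Conditions: DCC, 4-(dimethylamino)pyridine (cat.), CH2Cl2, 0 °C → rt
Reagents that add atoms: none
Why: Steglich esterification acylates the single free hydroxyl under nearly neutral conditions, so C6 next to the ketone is not epimerised and the E-enoate is not isomerised.

Step 16
Reactants: 25 the bis-silyl ether
Product: 26 target, (4S,5S,6R)-6-[(E)-4-hydroxy-2-methylbut-2-enoyloxy]-2-(hydroxymethyl)-5-isopropyl-4-(propanoyloxy)cyclohex-2-en-1-one
Conditions: HF·pyridine, pyridine, THF, 0 °C → rt
Reagents that add atoms: none
Why: Fluoride cleavage of both silyl ethers in a buffered acidic medium avoids the base-induced acyl migration and elimination to which the γ-acyloxy, α′-acyloxy enone is prone.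

**Compound list**
1 | methyl (E)-3-methoxyacrylate | CO/C=C/C(=O)OC | starting material
2 | methyl 3-acetoxy-2-iodo-3-methoxypropanoate (racemic diastereomer mixture) | COC(OC(C)=O)C(I)C(=O)OC | intermediate
3 | methyl (Z)-2-iodo-3-methoxyacrylate | CO/C=C(I)/C(=O)OC | intermediate
4 | (Z)-2-iodo-3-methoxyprop-2-en-1-ol | CO/C=C(I)/CO | intermediate
5 | (Z)-tert-butyl[(2-iodo-3-methoxyprop-2-en-1-yl)oxy]diphenylsilane | CO/C=C(I)/CO[Si](c1ccccc1)(c1ccccc1)C(C)(C)C | intermediate
6 | 2-chloro-N-methoxy-N-methylacetamide | CON(C)C(=O)CCl | starting material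
7 | 4-methoxybenzyl alcohol | COc1ccc(CO)cc1 | starting material
8 | N-methoxy-2-(4-methoxybenzyloxy)-N-methylacetamide | CON(C)C(=O)COCc1ccc(OC)cc1 | intermediate
9 | (Z)-[1-methoxy-3-(tert-butyldiphenylsilyloxy)prop-1-en-2-yl]magnesium chloride | CO/C=C([Mg]Cl)/CO[Si](c1ccccc1)(c1ccccc1)C(C)(C)C | intermediate
10 | (Z)-4-methoxy-1-(4-methoxybenzyloxy)-3-(tert-butyldiphenylsilyloxymethyl)but-3-en-2-one | CO/C=C(C(=O)COCc1ccc(OC)cc1)/CO[Si](c1ccccc1)(c1ccccc1)C(C)(C)C | intermediate
11 | (E)-4-methoxy-1-(4-methoxybenzyloxy)-3-(tert-butyldiphenylsilyloxymethyl)but-3-en-2-one | CO/C=C(CO[Si](c1ccccc1)(c1ccccc1)C(C)(C)C)/C(=O)COCc1ccc(OC)cc1 | intermediate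
12 | (1E,3Z)-3-(tert-butyldimethylsilyloxy)-2-(tert-butyldiphenylsilyloxymethyl)-1-methoxy-4-(4-methoxybenzyloxy)buta-1,3-diene | CO/C=C(CO[Si](c1ccccc1)(c1ccccc1)C(C)(C)C)/C(O[Si](C)(C)C(C)(C)C)=C/OCc1ccc(OC)cc1 | intermediate
13 | (E)-5-methylhex-3-en-2-one | CC(=O)/C=C/C(C)C | starting material
14 | endo cycloadduct, (3S,4S,5S,6R) | CO[C@@H]1C(CO[Si](c2ccccc2)(c2ccccc2)C(C)(C)C)=C(O[Si](C)(C)C(C)(C)C)[C@H](OCc2ccc(OC)cc2)[C@@H](C(C)C)[C@@H]1C(C)=O | intermediate
15 | 4-acetyl enone, (4R,5S,6R) | CC(=O)[C@@H]1C=C(CO[Si](c2ccccc2)(c2ccccc2)C(C)(C)C)C(=O)[C@H](OCc2ccc(OC)cc2)[C@H]1C(C)C | intermediate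
16 | C4 acetate, (4R,5S,6R) | CC(=O)O[C@@H]1C=C(CO[Si](c2ccccc2)(c2ccccc2)C(C)(C)C)C(=O)[C@H](OCc2ccc(OC)cc2)[C@H]1C(C)C | intermediate
17 | C4 alcohol, (4R,5S,6R) | O[C@@H]1C=C(CO[Si](c2ccccc2)(c2ccccc2)C(C)(C)C)C(=O)[C@H](OCc2ccc(OC)cc2)[C@H]1C(C)C | intermediate
18 | propanoic acid | CCC(=O)O | starting material
19 | C4 propanoate, (4S,5S,6R) | CCC(=O)O[C@H]1C=C(CO[Si](c2ccccc2)(c2ccccc2)C(C)(C)C)C(=O)[C@H](OCc2ccc(OC)cc2)[C@H]1C(C)C | intermediate
20 | C6 alcohol, (4S,5R,6R) | CCC(=O)O[C@H]1C=C(CO[Si](c2ccccc2)(c2ccccc2)C(C)(C)C)C(=O)[C@H](O)[C@H]1C(C)C | intermediate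
21 | (tert-butyldimethylsilyloxy)acetaldehyde | O=CCO[Si](C)(C)C(C)(C)C | starting material
22 | ethyl 2-(triphenylphosphoranylidene)propanoate | CCOC(=O)C(C)=P(c1ccccc1)(c1ccccc1)c1ccccc1 | starting material
23 | ethyl (E)-4-(tert-butyldimethylsilyloxy)-2-methylbut-2-enoate | CCOC(=O)/C(C)=C/CO[Si](C)(C)C(C)(C)C | intermediate
24 | (E)-4-(tert-butyldimethylsilyloxy)-2-methylbut-2-enoic acid | OC(=O)/C(C)=C/CO[Si](C)(C)C(C)(C)C | intermediate
25 | bis-silyl ether of the target, (4S,5S,6R) | CCC(=O)O[C@H]1C=C(CO[Si](c2ccccc2)(c2ccccc2)C(C)(C)C)C(=O)[C@H](OC(=O)/C(C)=C/CO[Si](C)(C)C(C)(C)C)[C@H]1C(C)C | intermediate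
26 | CNP0285949.1, (4S,5S,6R) | CCC(=O)O[C@H]1C=C(CO)C(=O)[C@H](OC(=O)/C(C)=C/CO)[C@H]1C(C)C | target

**Step count**
Total steps: 16.
Longest linear sequence: 13 steps (1–3, 5–12, 15, 16) from 1. Step 4 and steps 13–14 are side branches.

**Steps most likely to fail**

Step 7. Slow addition to the β-branched enone may leave the acidic cation time to consume the diene. This could happen by protodesilylation, by ionisation at the allylic C7–O bond, or by silyl transfer that releases an achiral silyl triflimide catalyst. Conversion and facial selectivity would then erode.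
- The fallback replaces one-point activation by a strong boron acid with two-point chelation of an imide by a mild divalent-copper complex. It sets out from 12 and returns at 14.
- Commercial (E)-4-methylpent-2-enoic acid with pivaloyl chloride and Et3N gives the mixed pivalic anhydride F1.
- F1 acylates lithiated oxazolidin-2-one to give 3-[(E)-4-methylpent-2-enoyl]oxazolidin-2-one F2.
- F2 and 12 react under [Cu(L)](SbF6)2 (10 mol %, L = 2,2′-isopropylidenebis[(4S)-4-tert-butyl-2-oxazoline]) in CH2Cl2 at −20 °C. This should give the endo imide cycloadduct F3.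
- MeNHOMe·HCl with i-PrMgCl in THF converts F3 into the N-methoxy-N-methylamide F4, and MeMgBr turns F4 into 14.

Step 11. The alkoxyphosphonium ion at C4, flanked by the isopropyl-bearing C5, may be displaced only slowly by the weakly acidic propanoic acid. Acyl transfer with retention, or elimination toward a dienone and aromatisation, could then compete.
- The fallback replaces phosphonium activation with a sulfonate leaving group and a naked carboxylate. It sets out from 17 and returns at 19.
- ClCH2SO2Cl in pyridine at 0 °C gives the C4 chloromethanesulfonate F5.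
- CsO2CCH2CH3 with 18-crown-6 in toluene displaces F5 with inversion to give 19.

Step 9. Peracid addition to the hindered acetyl group may be slow. Enolisation of the doubly activated C4–H would then have time to move the alkene or start aromatisation with loss of the C6 ether, and the anisyl ring might be oxidised.
- The fallback carries C4 as a formyl group, which takes up peracid much faster and leaves a very labile ester. It sets out from 12 and returns at 17.
- Diene 12 and commercial (E)-4-methylpent-2-enal react under the (S)-enantiomer of the same oxazaborolidine with (CF3SO2)2NH. The formyl C–H···O binding mode exposes the other alkene face, which is why the antipode is used. This gives the aldehyde cycloadduct F6.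
- 1 M aq. HCl in THF gives the 4-formyl enone F7.
- mCPBA gives the C4 formate F8 with retention, and KHCO3 in MeOH at 0 °C releases 17.

**Further compounds**
F1 | step 7 | (E)-4-methylpent-2-enoic pivalic anhydride | CC(C)/C=C/C(=O)OC(=O)C(C)(C)C
F2 | step 7 | 3-[(E)-4-methylpent-2-enoyl]oxazolidin-2-one | CC(C)/C=C/C(=O)N1CCOC1=O
F3 | step 7 | imide cycloadduct (as 14, 2-oxooxazolidine-3-carbonyl in place of acetyl) | CO[C@@H]1C(CO[Si](c2ccccc2)(c2ccccc2)C(C)(C)C)=C(O[Si](C)(C)C(C)(C)C)[C@H](OCc2ccc(OC)cc2)[C@@H](C(C)C)[C@@H]1C(=O)N3CCOC3=O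
F4 | step 7 | N-methoxy-N-methylamide cycloadduct (as 14, C(=O)N(OMe)Me in place of acetyl) | CO[C@@H]1C(CO[Si](c2ccccc2)(c2ccccc2)C(C)(C)C)=C(O[Si](C)(C)C(C)(C)C)[C@H](OCc2ccc(OC)cc2)[C@@H](C(C)C)[C@@H]1C(=O)N(C)OC
F5 | step 11 | C4 chloromethanesulfonate of 17 | ClCS(=O)(=O)O[C@@H]1C=C(CO[Si](c2ccccc2)(c2ccccc2)C(C)(C)C)C(=O)[C@H](OCc2ccc(OC)cc2)[C@H]1C(C)C
F6 | step 9 | aldehyde cycloadduct (as 14, formyl in place of acetyl) | CO[C@@H]1C(CO[Si](c2ccccc2)(c2ccccc2)C(C)(C)C)=C(O[Si](C)(C)C(C)(C)C)[C@H](OCc2ccc(OC)cc2)[C@@H](C(C)C)[C@@H]1C=O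
F7 | step 9 | 4-formyl enone (as 15, formyl in place of acetyl) | O=C[C@@H]1C=C(CO[Si](c2ccccc2)(c2ccccc2)C(C)(C)C)C(=O)[C@H](OCc2ccc(OC)cc2)[C@H]1C(C)C
F8 | step 9 | C4 formate (as 16, formyloxy in place of acetoxy) | O=CO[C@@H]1C=C(CO[Si](c2ccccc2)(c2ccccc2)C(C)(C)C)C(=O)[C@H](OCc2ccc(OC)cc2)[C@H]1C(C)C
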